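# Total synthesis of methyl 15,16-dihydroxy-5β-labda-8(17),13E-dien-19-oate (28) from (+)-podocarpic acid

## The problem

- Target 28 is a labdane-type methyl ester with a cis-fused decalin. Labdane numbering is used for every compound after the arene cleavage. H5, the C10 methyl C20, the ester carbon C19 on C4 and the side-chain carbon C11 on C9 are all β. The C4 methyl C18 is α. This is (4S,5S,9S,10R).
- C4, C5 and C10 are contiguous in ring A and two of them are quaternary. None can be repaired once made, so they should come from a source that raises no selectivity question.
- C9 lies between the quaternary C10 and C8. Ring A can influence it only through conformation, but it stays adjustable as long as C8 is a carbonyl carbon.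
- The cis-decalin has two chair–chair folds and neither is comfortable. The fold with C11 equatorial tucks C18 over ring B, within reach of C7 and C9; the other fold carries C11 axial. An "equatorial is best" argument therefore does not secure C9.
- Several groups are fragile.
  - Protic acid moves the exocyclic C8=C17 alkene into the ring or lets an oxygen function at C12 add to C8, and borane adds to it.
  - The geometry of the trisubstituted C13=C14 alkene (C12 cis to C15) must be built and cannot be equilibrated.
  - The two allylic alcohols also need gentle handling.
  - The neopentyl C19 ester, by contrast, is robust and can be carried from early on.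
- Two features of the skeleton open the route.
  - **Ring A maps onto podocarpic acid.** Read as C4(CH3, C19)–C5(H, C6)–C10(CH3, C9), ring A coincides with ring A of (+)-podocarpic acid 1 after a half turn about the C2···C5 axis that exchanges C4 and C10. The carboxyl carbon of 1 becomes C9, its C6–C7 bridge stays C6–C7, and its two ring-fusion arene carbons become C8 and C19.
  - **C8 and C12 form a dissonant pair.** With C17 read as a masked oxygen and C12 as a carboxyl carbon, C8 and C12 are 1,4-related carbonyl carbons. This pattern calls for an acyl radical (or acyl anion equivalent) at C8 adding to C9 of a C9=C11–C12 enoate, and that bond closes ring B.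

## Retrosynthesis

**C12–C13.** Cutting here (28 ⇒ bis-silyl ether 27 ⇒ primary iodide 21 + alkenyl iodide 25) separates the stereochemistry of the decalin from the geometry of the side chain.
- The neighbouring cuts are worse. An olefination across C13=C14 would have to tell CH2OH from CH2CH2R on a ketone. A cut at C11–C12 needs an allylic electrophile that can react at either end.
- The forward sp3–sp2 Negishi coupling must keep the alkene geometry and tolerate an ester and a 1,1-disubstituted alkene. An alkylzinc iodide from direct zinc insertion meets both demands.

**C13–I and C14–H (25 ⇒ 24 ⇒ 22).** No carbon–carbon bond is cut. H and I are removed from a symmetrical alkyne. Anti addition directed by a propargylic alkoxide places the two CH2O groups trans and iodine cis to C15, which is the required geometry. The precursor, but-2-yne-1,4-diol 22, is a bulk chemical.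

**C12 oxidation level and C8=C17 (21 ⇒ 20 ⇒ 18 ⇒ 16 ⇒ 14).**
- The iodide goes back to alcohol 20, acid 18 and tert-butyl ester 16 without skeletal change. The forward reagents must avoid protic acid and borane because of C8=C17.
- Cutting C8=C17 gives keto ester 14, where C9 is α to a carbonyl. The methylenation must therefore be non-basic.
- The same acidity is used to advantage. Enamine 15 is placed between 14 and 16 so that allylic strain, not the history of the sample, decides C9.

**C8–C9 (14 ⇒ 13), the key cut.**
- It is the only ring-B bond whose two ends are both carboxyl-derived carbons of degraded 1.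
- Cuts at C5–C6 or C9–C10 would destroy pool-derived stereocentres. A C7–C8 cut offers no polarity handle. A C9–C11 cut (alkylation of a C8 ketone) would enolise toward C7 and still leave ring B to be made.
- Precursor 13 is monocyclic, with one ring and one stereocentre fewer.
- The forward reaction must close the ring before the acyl radical is reduced or loses CO. The cis fusion follows from the substrate. C9 is not rigorously controlled (see step 10).

**C9=C11 (13 ⇒ 11 ⇒ 10 ⇒ 8 + 9).** An olefination of the non-enolisable neopentyl aldehyde 8 with phosphonate 9 adds C11 and C12. The tert-butyl group and the hindrance at C19 leave the C8 methyl ester as the only ester that mild hydroxide can open, so the three carboxyls are told apart without extra protecting groups.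

**Reconnection of C8 and C19 in an arene (8 ⇒ 7 ⇒ 6 ⇒ 5 ⇒ 4).** Read backwards, the two carboxyl carbons of diacid 5 are joined through four further carbons into the phenol ring of 4. The forward oxidation cleaves only aromatic carbon–carbon bonds, so C4, C5 and C10 are untouched. It must attack the ring faster than the benzylic C7 methylene, which is why the phenol is kept free.

**Adjustment of C9 (4 ⇒ 2 ⇒ 1).** The carboxyl of 1 is lowered to the alcohol level and masked as an acetate before the oxidation. C9 therefore never has to be distinguished from two other carboxyl groups.

## Roads not taken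

**Alternative 1:** The cut is C4–C5.
- *Forward step.* The racemic α-methyl aldehyde A1, a 4,4-disubstituted cyclohexadienone with a C1–C4 tether, would be condensed with a chiral primary amine. The enamine carbon C4 then adds to one of the two enantiotopic β-carbons and gives the cis-fused enone aldehyde A2.
- *Merits.* Ring A, C4, C5 and C10 arise in one catalytic step from an achiral ring, and the cis fusion is the natural outcome. In brevity up to the bicycle, and in independence from a natural source, this road is better than the chosen one.
- *Weak points.*
  - C4 is quaternary, so the nucleophile is a trisubstituted enamine. Its geometry, together with the dienone face, decides C4 against C5 and C10.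
  - Both enantiomers of A1 must funnel through one enamine geometry.
  - The new bond joins a fully substituted carbon to a carbon next to the quaternary C10.
  - A2 carries its oxygen at C7 and nothing at C9. It still needs a conjugate addition at C9 (syn to C20), a one-carbon unit at C8, removal of the C7 oxygen and oxidation of the formyl group. These operations use up the steps that were saved.
- *Comparison.* The chosen plan offers certainty at C4, C5 and C10, and a key product 14 that already has oxygen at C8 and C11–C12 in place. C9 is no easier on either road.

**Alternative 2:** The cuts are C3–C4 and C5–C10.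
- *Forward step.* The open-chain triene A3 has a Z-configured C1=C10 diene terminus and an E-2-methyl enoate. It would undergo an intramolecular Diels–Alder reaction to the octalin A4.
- *Merits.* Both rings and both quaternary carbons form at once. A4 already has the C8 ketal and the C9 arm, so C9 is a given and not a problem. In this respect, and in the short endgame, it is better than the chosen plan.
- *Weak points.*
  - A Z-diene whose inner substituent is the branched C9 reaches the s-cis form only against severe strain and is prone to 1,5-hydrogen shift.
  - The dienophile is trisubstituted and only singly activated.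
  - Both new σ-bonds end at carbons that become quaternary.
  - One stereocentre next to a ketal must choose the diene face and the endo or exo mode.
  - A3 needs an asymmetric synthesis of C9 and two defined alkene geometries, and the C1=C2 alkene must be removed later.
- *Comparison.* The chosen plan makes one bond where this road makes two. That bond is formed by a fast, polarity-matched radical addition, and the three hardest centres are bought.

**Alternative 3:** The cuts are C5–C6 and C9–C10.
- *Forward step.* The ring-A enal A5 and the 1-alkyl-3-silyloxydiene A6 would combine under Lewis acid to the angular aldehyde A7.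
- *Merits.* The step is convergent and the cis fusion is automatic. The endo rule ties C11 to the angular formyl group, so the relation between C9 and C10 comes out correctly by a suprafacial mechanism. This is a real advantage over the chosen plan.
- *Weak points.*
  - The dienophile alkene is trisubstituted and C5 is flanked by the quaternary C4.
  - Facial selection rests on the small difference between CH3 and CO2CH3 at C4.
  - The angular formyl group must be reduced to a methyl at a neopentyl position.
  - The oxygen sits at C7 and must be moved to C8.
  - A5 needs its own enantioselective synthesis of a quaternary centre.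
- *Comparison.* The chosen plan has no redox correction on the ring skeleton and no facial question at C4, C5 or C10. It pays with a C9 centre that has to be set by a separate equilibration.

Key step: step 10

Remark on the chemistry: the structure is taken as drawn (5β-H, 9α-H, 10β-CH3, 4β-CO2CH3, C12 cis to C15). In the seco compounds "α" is the face of ring A that carries C9, C6 and C18, and "β" is the face with C20, H5 and C19.

## Route

Step 1
Reactants: 1 (+)-podocarpic acid
Product: 2 podocarpa-8,11,13-triene-12,19-diol (4β-CH2OH; 4α-CH3; 5α-H; 10β-CH3)
Conditions: LiAlH4, THF, reflux; aq. NaOH work-up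
Reagents that add atoms: none
Why: Hydride reduction of a carboxylate; the axial neopentyl carboxyl needs LiAlH4 at reflux, the phenoxide is inert and no stereocentre is touched.

Step 2
Reactants: 2 podocarpa-8,11,13-triene-12,19-diol
Product: 4 19-acetoxypodocarpa-8,11,13-trien-12-ol, via diacetate 3 (not isolated)
Conditions: Ac2O, pyridine, DMAP (cat.), CH2Cl2, rt; evaporate; K2CO3 (cat.), MeOH, 0 °C
Reagents that add atoms: acetic anhydride, CC(=O)OC(C)=O
Why: Exhaustive O-acetylation followed by chemoselective methanolysis, since an aryl acetate is far more electrophilic than a hindered neopentyl acetate. The freed phenol keeps the arene electron-rich for step 3, and the acetate shields C19-OH (the future C9) from oxidation.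

Step 3
Reactants: 4 19-acetoxypodocarpa-8,11,13-trien-12-ol
Product: 5 ring-A diacid [C4: α-CH3/β-CO2H; C5: β-H/α-CH2CH2CO2H; C10: β-CH3/α-CH2OAc]
Conditions: RuCl3·xH2O (cat.), NaIO4, EtOAc–MeCN–H2O, rt
Reagents that add atoms: sodium periodate, [Na+].[O-]I(=O)(=O)=O; water, O
Why: Catalytic RuO4 degradation of an arene to carboxylic acids; the phenol ring is attacked first, its four CH/C–OH carbons are burnt to CO2 and the two ring-fusion carbons remain as carboxyl carbons. Only aromatic C–C bonds break, so the three stereocentres persist; after the half turn the new acids are C8 and C19.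

Step 4
Reactants: 5 ring-A diacid
Product: 6 dimethyl ester of 5 (C8 and C19 CO2CH3; C10 α-CH2OAc)
Conditions: MeI, K2CO3, DMF, rt
Reagents that add atoms: iodomethane, CI
Why: SN2 alkylation of carboxylates takes place at oxygen, away from the acyl carbon, so the tertiary C19 acid should esterify as readily as the C8 acid.

Step 5
Reactants: 6 dimethyl ester acetate
Product: 7 C9 alcohol (C10 α-CH2OH; C8 and C19 methyl esters)
Conditions: K2CO3 (cat.), MeOH, rt to 40 °C
Reagents that add atoms: none
Why: Base-catalysed transesterification; exchange at the methyl esters is degenerate in methanol. A δ-lactone onto C19 cannot form because C9 and C19 are trans-1,3 on ring A.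

Step 6
Reactants: 7 C9 alcohol
Product: 8 C9 aldehyde (C10 α-CHO; C8 and C19 methyl esters)
Conditions: Dess–Martin periodinane, CH2Cl2, rt
Reagents that add atoms: none
Why: Dess–Martin oxidation of a neopentyl primary alcohol; the aldehyde has no α-hydrogen, so it can neither epimerise nor enolise.

Step 7
Reactants: 8 C9 aldehyde; 9 tert-butyl diethylphosphonoacetate
Product: 10 (E)-enoate triester (C10 α-CH=CH–CO2tBu; C8 and C19 methyl esters)
Conditions: 9, NaH, THF, 0 °C; then 8, rt to 50 °C
Reagents that add atoms: none
Why: Horner–Wadsworth–Emmons olefination; the phosphonate anion is more nucleophilic than the corresponding stabilised ylide, which matters for an α-quaternary aldehyde. A bulky aldehyde substituent favours the E-alkene.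

Step 8
Reactants: 10 (E)-enoate triester
Product: 11 C8 carboxylic acid (C19 methyl ester and tert-butyl enoate retained)
Conditions: LiOH, THF–MeOH–H2O, 0 °C to rt; then 1 M HCl
Reagents that add atoms: lithium hydroxide, [Li+].[OH-]
Why: Saponification selected by hindrance; only the primary-alkyl C8 ester is open to hydroxide, the C19 ester sits on a quaternary carbon and the tert-butyl ester resists acyl attack.

Step 9
Reactants: 11 C8 carboxylic acid; 12 diphenyl diselenide
Product: 13 C8 Se-phenyl selenoester (C5 α-CH2CH2C(O)SePh; C10 α-(E)-CH=CH–CO2tBu; C4 β-CO2CH3)
Conditions: (PhSe)2, n-Bu3P, CH2Cl2, rt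
Reagents that add atoms: none
Why: Redox condensation of a carboxylic acid with diselenide and phosphine through an acyloxyphosphonium ion; the conditions are neutral and the hindered β-carbon of the enoate should not take up selenol.

Step 10
Reactants: 13 C8 Se-phenyl selenoester
Product: 14 19-methyl 12-tert-butyl 8-oxo-13,14,15,16,17-pentanor-5β-labdane-12,19-dioate (cis-fused; 9α-H; C11 β)
Conditions: (Me3Si)3SiH, Et3B, air, PhH (0.01 M), rt, slow addition of silane
Reagents that add atoms: none
Why: Ethyl radicals from Et3B/O2 start a chain in which (Me3Si)3Si• abstracts PhSe from 13; the C8 σ-acyl radical, nucleophilic and slow to lose CO because only a primary alkyl radical would result, adds to C9, the β-carbon of the E-enoate, and the C11 α-ester radical takes hydrogen from the silane. The closest known reaction type is the 6-exo cyclisation of selenoester-derived acyl radicals onto α,β-unsaturated esters. Ring B closes 6-exo-trig; the 7-endo mode would place the nucleophilic radical on the α-carbon C11 and is polarity-mismatched. The fusion must be cis because C6 and C9 stand cis on C5 and C10 (axial/equatorial in either chair of ring A) and neither centre is touched. C9 is the one new stereocentre and is set by the enoate face that meets C8: in the podocarpate-like chair (enoate axial) only the C11-equatorial approach is open and gives 14, but C7 must then pass the axial C18 at syn-pentane distance, whereas in the flipped chair (acyl arm axial, enoate equatorial) that contact is absent and 14 results from the C11-pseudo-axial orientation, its 9-epimer from the pseudo-equatorial one. Two of the three accessible transition states lead to 14, yet ring A is not locked and the margin is expected to be small, so the step is asked only for chemoselectivity (closure before hydrogen transfer or decarbonylation), which dilution, a slow hydrogen donor and room temperature should secure. The C9 ratio is made irrelevant by step 11.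

Step 11
Reactants: 14 keto ester (carried on with any 9-epimer that accompanies it)
Product: 15 Δ7-pyrrolidine enamine of 14 (C7=C8; N on C8; C11 pseudo-axial on the β face)
Conditions: pyrrolidine, PPTS (cat.), 4 Å MS, PhH, reflux; evaporate
Reagents that add atoms: pyrrolidine, C1CCNC1
Why: Enamine condensation under equilibrating conditions; C9 epimerises through the iminium/Δ8(9) tautomers, and allylic 1,3-strain between the pyrrolidine α-CH2 and an equatorial C11 forces the less substituted Δ7 enamine to carry C11 pseudo-axial. In the unstrained fold (C19 and C20 axial on ring A) pseudo-axial at C9 is the β face, while the 9-epimer could be pseudo-axial only in the fold that points C11 at C4, so both ketone epimers should converge on 15. This is the known contra-thermodynamic epimerisation of 2-alkylcyclohexanones through their pyrrolidine enamines.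

Step 12
Reactants: 15 Δ7-pyrrolidine enamine
Product: 16 19-methyl 12-tert-butyl 13,14,15,16-tetranor-5β-labd-8(17)-ene-12,19-dioate, via keto ester 14 (not isolated)
Conditions: AcOH–NaOAc buffer, THF–H2O, 0 °C; extract, dry; Cp2TiMe2, toluene, 70 °C, dark
Reagents that add atoms: dimethyltitanocene, [CH3-].[CH3-].[CH-]1C=CC=C1.[CH-]1C=CC=C1.[Ti+4]; water, O (oxygen of 14 only)
Why: Buffered hydrolysis protonates the enamine at C7 and releases 14 with C9 untouched; the crude ketone is not chromatographed. Petasis methylenation (Cp2Ti=CH2 by loss of methane) is non-basic, so enolisation toward C9 is avoided, and it takes a ketone before the hindered methyl and tert-butyl esters.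

Step 13
Reactants: 16 methylene diester
Product: 18 19-methyl hydrogen 13,14,15,16-tetranor-5β-labd-8(17)-ene-12,19-dioate (free C12 acid), via trimethylsilyl ester 17 (not isolated)
Conditions: TMSOTf, 2,6-lutidine, CH2Cl2, 0 °C to rt; aq. citric acid
Reagents that add atoms: trimethylsilyl triflate, C[Si](C)(C)OS(=O)(=O)C(F)(F)F (silicon of 17 only)
Why: Silyl-triflate-mediated cleavage of a tert-butyl ester by alkyl–oxygen fission, buffered by lutidine. No free protic acid is present, so C8=C17 should neither migrate nor capture the C12 carboxyl as a γ-lactone, as it could in trifluoroacetic acid.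

Step 14
Reactants: 18 C12 acid
Product: 20 methyl 12-hydroxy-13,14,15,16-tetranor-5β-labd-8(17)-en-19-oate, via mixed anhydride 19 (not isolated)
Conditions: i-BuOCOCl, N-methylmorpholine, THF, −15 °C; NaBH4, H2O, 0 °C
Reagents that add atoms: isobutyl chloroformate, CC(C)COC(=O)Cl (carbonate part of 19 only)
Why: Mixed carbonic anhydride activation and borohydride reduction; it reduces only the activated acyl group and spares the alkene, which borane would hydroborate, and the hindered C19 ester.

Step 15
Reactants: 20 C12 alcohol
Product: 21 methyl 12-iodo-13,14,15,16-tetranor-5β-labd-8(17)-en-19-oate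
Conditions: PPh3, imidazole, I2, CH2Cl2, 0 °C (premixed); then 20
Reagents that add atoms: iodine, II
Why: Appel-type iodination of a primary alcohol. The phosphine–iodine adduct is formed before the alcohol is added, so no free iodine remains to trigger 5-exo iodoetherification onto C8=C17.

Step 16
Reactants: 22 but-2-yne-1,4-diol
Product: 24 (Z)-2-iodobut-2-ene-1,4-diol, via alkenylaluminate 23 (not isolated)
Conditions: Red-Al, THF, 0 °C to rt; I2, THF, −78 °C to rt
Reagents that add atoms: iodine, II; Red-Al, [Na+].COCCO[AlH2-]OCCOC (aluminium of 23 only)
Why: Alkoxide-directed trans-hydroalumination of a propargylic alcohol places aluminium in a five-membered ring, cis to the directing CH2O, and hydrogen anti to it. Iodinolysis with retention gives the Z-iodide, in which the two CH2OH groups are trans.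

Step 17
Reactants: 24 (Z)-2-iodobut-2-ene-1,4-diol
Product: 25 (Z)-1,4-bis(tert-butyldimethylsilyloxy)-2-iodobut-2-ene
Conditions: TBSCl, imidazole, DMF, rt
Reagents that add atoms: tert-butyldimethylsilyl chloride, CC(C)(C)[Si](C)(C)Cl
Why: Standard silylation of two primary allylic alcohols; it removes the acidic protons that would destroy the organozinc partner.

Step 18
Reactants: 21 C12 iodide; 25 bis-silylated (Z)-alkenyl iodide
Product: 27 methyl 15,16-bis(tert-butyldimethylsilyloxy)-5β-labda-8(17),13E-dien-19-oate, via alkylzinc iodide 26 (not isolated)
Conditions: 21, Zn dust (BrCH2CH2Br, TMSCl act.), LiCl, THF, 40 °C; then 25, PdCl2(dppf) (cat.), rt to 50 °C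
Reagents that add atoms: zinc, [Zn] (zinc of 26 only)
Why: Direct zinc insertion into a primary alkyl iodide tolerates the ester. Negishi coupling with an alkenyl iodide proceeds with retention at sp2 carbon, so C12 takes the place of iodine, cis to C15; a bidentate phosphine suppresses β-hydride elimination.

Step 19
Reactants: 27 bis-silyl ether
Product: 28 methyl 15,16-dihydroxy-5β-labda-8(17),13E-dien-19-oate, (4S,5S,9S,10R), the target
Conditions: TBAF, THF, 0 °C to rt
Reagents that add atoms: none
Why: Fluoride desilylation is neutral to mildly basic; both alkenes and the hindered methyl ester are inert and no stereocentre is labile at this stage.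

## Compound list

1 | (+)-podocarpic acid (12-hydroxypodocarpa-8,11,13-trien-19-oic acid) | OC(=O)[C@@]1(C)CCC[C@]2(C)c3cc(O)ccc3CC[C@@H]12 | starting material
2 | podocarpa-8,11,13-triene-12,19-diol | OC[C@@]1(C)CCC[C@]2(C)c3cc(O)ccc3CC[C@@H]12 | intermediate
3 | 12,19-diacetoxypodocarpa-8,11,13-triene | CC(=O)OC[C@@]1(C)CCC[C@]2(C)c3cc(OC(C)=O)ccc3CC[C@@H]12 | intermediate
4 | 19-acetoxypodocarpa-8,11,13-trien-12-ol | CC(=O)OC[C@@]1(C)CCC[C@]2(C)c3cc(O)ccc3CC[C@@H]12 | intermediate
5 | ring-A diacid with C10 α-CH2OAc | OC(=O)CC[C@H]1[C@](C)(CCC[C@]1(C)C(O)=O)COC(C)=O | intermediate
6 | dimethyl ester of 5 | COC(=O)CC[C@H]1[C@](C)(CCC[C@]1(C)C(=O)OC)COC(C)=O | intermediate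
7 | C9 alcohol, C8/C19 dimethyl ester | COC(=O)CC[C@H]1[C@](C)(CCC[C@]1(C)C(=O)OC)CO | intermediate
8 | C9 aldehyde, C8/C19 dimethyl ester | COC(=O)CC[C@H]1[C@](C)(CCC[C@]1(C)C(=O)OC)C=O | intermediate
9 | tert-butyl diethylphosphonoacetate | CCOP(=O)(CC(=O)OC(C)(C)C)OCC | starting material
10 | (E)-enoate triester | COC(=O)CC[C@H]1[C@](C)(CCC[C@]1(C)C(=O)OC)/C=C/C(=O)OC(C)(C)C | intermediate
11 | C8 acid with C19 methyl ester and tert-butyl (E)-enoate | OC(=O)CC[C@H]1[C@](C)(CCC[C@]1(C)C(=O)OC)/C=C/C(=O)OC(C)(C)C | intermediate
12 | diphenyl diselenide | c1ccc(cc1)[Se][Se]c1ccccc1 | starting material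
13 | C8 Se-phenyl selenoester (seco precursor of the key step) | O=C([Se]c1ccccc1)CC[C@H]2[C@](C)(CCC[C@]2(C)C(=O)OC)/C=C/C(=O)OC(C)(C)C | intermediate
14 | cis-fused 8-oxo decalin with C9 β-CH2CO2tBu | O=C1CC[C@H]2[C@](C)(CCC[C@]2(C)C(=O)OC)[C@H]1CC(=O)OC(C)(C)C | intermediate
15 | Δ7-pyrrolidine enamine of 14 | C1(N3CCCC3)=CC[C@H]2[C@](C)(CCC[C@]2(C)C(=O)OC)[C@H]1CC(=O)OC(C)(C)C | intermediate
16 | 8(17)-methylene tert-butyl ester | C=C1CC[C@H]2[C@](C)(CCC[C@]2(C)C(=O)OC)[C@H]1CC(=O)OC(C)(C)C | intermediate
17 | 8(17)-methylene trimethylsilyl ester | C=C1CC[C@H]2[C@](C)(CCC[C@]2(C)C(=O)OC)[C@H]1CC(=O)O[Si](C)(C)C | intermediate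
18 | 8(17)-methylene C12 acid | C=C1CC[C@H]2[C@](C)(CCC[C@]2(C)C(=O)OC)[C@H]1CC(=O)O | intermediate
19 | isobutyl carbonic mixed anhydride of 18 | C=C1CC[C@H]2[C@](C)(CCC[C@]2(C)C(=O)OC)[C@H]1CC(=O)OC(=O)OCC(C)C | intermediate
20 | C12 alcohol | C=C1CC[C@H]2[C@](C)(CCC[C@]2(C)C(=O)OC)[C@H]1CCO | intermediate
21 | C12 iodide | C=C1CC[C@H]2[C@](C)(CCC[C@]2(C)C(=O)OC)[C@H]1CCI | intermediate
22 | but-2-yne-1,4-diol | OCC#CCO | starting material
23 | disodium cyclic alkenylaluminate from 22 and two Red-Al | [Na+].[Na+].COCCO[Al-]1(OCCOC)OCC=C1CO[AlH-](OCCOC)OCCOC | intermediate
24 | (Z)-2-iodobut-2-ene-1,4-diol | OC/C=C(\I)CO | intermediate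
25 | (Z)-1,4-bis(tert-butyldimethylsilyloxy)-2-iodobut-2-ene | CC(C)(C)[Si](C)(C)OC/C=C(\I)CO[Si](C)(C)C(C)(C)C | intermediate
26 | C12 alkylzinc iodide | C=C1CC[C@H]2[C@](C)(CCC[C@]2(C)C(=O)OC)[C@H]1CC[Zn]I | intermediate
27 | 15,16-bis-TBS ether of the target | C=C1CC[C@H]2[C@](C)(CCC[C@]2(C)C(=O)OC)[C@H]1CC/C(=C\CO[Si](C)(C)C(C)(C)C)CO[Si](C)(C)C(C)(C)C | intermediate
28 | methyl 15,16-dihydroxy-5β-labda-8(17),13E-dien-19-oate | C=C1CC[C@H]2[C@](C)(CCC[C@]2(C)C(=O)OC)[C@H]1CC/C(=C\CO)CO | target

## Step count and least certain steps

Total: 19 steps. Longest linear sequence: 17 steps from 1 (steps 1–15, 18, 19).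

**Step 10 (key step).**
- *What may go wrong.* Addition to C9 is slowed by the adjacent quaternary C10, so hydrogen transfer to the acyl radical or loss of CO may overtake ring closure. Facial discrimination at C9 may also be poor, because ring A can flip.
- *Fallback.* The same C8–C9 bond is closed by polar umpolung under catalyst control. Setting out from 11, BH3·SMe2 reduces the free acid chemoselectively to the primary alcohol F1, and Dess–Martin oxidation gives the aldehyde F2. An intramolecular Stetter reaction then closes ring B through the Breslow intermediate, using a chiral aminoindanol-derived triazolium salt and a base in toluene. The catalyst enantiomer is chosen to match the 9β outcome. The route is rejoined at 14.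

**Step 11.**
- *What may go wrong.* Condensation at a ketone flanked by the tertiary C9 may be slow or incomplete. Tautomerisation through the crowded Δ8(9) form may be too slow to equilibrate C9.
- *Fallback.* Convergence is given up in favour of separation and recycling. Setting out from 14 as obtained in step 10, the sample is equilibrated with DBU in toluene and chromatographed. The 9-epimeric keto ester F3 is returned to the equilibration, and pure 14 is taken directly into the methylenation stage of step 12. The route is rejoined at 14.

**Step 12.**
- *What may go wrong.* The C8 carbonyl of 14 is screened on the α face by the axial C1 and on the β face by the axial C11. The titanium methylidene may therefore add slowly, and prolonged heating invites enolisation with loss of the C9 configuration, or attack on the esters.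
- *Fallback.* C17 is brought in without any addition to the carbonyl carbon. Setting out from 14, kinetic deprotonation at C7 (KHMDS, −78 °C) and PhNTf2 give the Δ7-enol triflate F4. Palladium-catalysed Kumada coupling with Me3SiCH2MgCl gives the allylsilane F5. Protodesilylation with camphorsulfonic acid in CH2Cl2–MeOH at 0 °C (SE2′) protonates C7 and moves the double bond to C8=C17. The route is rejoined at 16.

**Step 3.**
- *What may go wrong.* Oxidation of the benzylic C7 methylene may compete with attack on the ring, which would shorten the C5 arm after cleavage. Degradation may also stop at partly oxidised ring fragments.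
- *Fallback.* The metal-oxo oxidation is replaced by cycloaddition chemistry. Exhaustive ozonolysis of the phenol 4 (O3, CH2Cl2–MeOH, −78 °C) is followed by an oxidative work-up with H2O2 in formic acid. Ozone does not touch benzylic C–H bonds. It sets out from 4 and rejoins at 5. This fallback makes no compound outside the list (F0).

**Step 18.**
- *What may go wrong.* Zinc insertion may be sluggish, the alkylzinc may be protonated, or β-hydride elimination may occur after transmetalation. Each leads to reduction in place of coupling.
- *Fallback.* The roles of the partners are reversed. Setting out from 25, iodine–magnesium exchange with i-PrMgCl·LiCl (THF, −40 °C) gives the alkenylmagnesium chloride F6, and ZnBr2 converts it into the alkenylzinc bromide F7. F7 is coupled with the alkyl iodide 21 as electrophile under Pd2(dba)3, tricyclopentylphosphine and N-methylimidazole. The route is rejoined at 27.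

## Further compounds

F1 | step 10 | C8 primary alcohol with C19 methyl ester and tert-butyl (E)-enoate | OCCC[C@H]1[C@](C)(CCC[C@]1(C)C(=O)OC)/C=C/C(=O)OC(C)(C)C
F2 | step 10 | C8 aldehyde with C19 methyl ester and tert-butyl (E)-enoate | O=CCC[C@H]1[C@](C)(CCC[C@]1(C)C(=O)OC)/C=C/C(=O)OC(C)(C)C
F3 | step 11 | 9-epimer of 14 (C11 α, 9β-H) | O=C1CC[C@H]2[C@](C)(CCC[C@]2(C)C(=O)OC)[C@@H]1CC(=O)OC(C)(C)C
F4 | step 12 | Δ7-enol triflate of 14 | FC(F)(F)S(=O)(=O)OC1=CC[C@H]2[C@](C)(CCC[C@]2(C)C(=O)OC)[C@H]1CC(=O)OC(C)(C)C
F5 | step 12 | Δ7 allylsilane (C8–CH2SiMe3) | C[Si](C)(C)CC1=CC[C@H]2[C@](C)(CCC[C@]2(C)C(=O)OC)[C@H]1CC(=O)OC(C)(C)C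
F0 | step 3 | none | none
F6 | step 18 | alkenylmagnesium chloride from 25 | CC(C)(C)[Si](C)(C)OC/C=C(\[Mg]Cl)CO[Si](C)(C)C(C)(C)C
F7 | step 18 | alkenylzinc bromide from 25 | CC(C)(C)[Si](C)(C)OC/C=C(\[Zn]Br)CO[Si](C)(C)C(C)(C)C
A1 | alternative 1 | rac-2-methyl-5-(1-methyl-4-oxocyclohexa-2,5-dien-1-yl)pentanal | O=CC(C)CCCC1(C)C=CC(=O)C=C1
A2 | alternative 1 | cis-fused 7-oxo-8-ene with 4β-formyl group (5β-H, 10β-CH3) | C=1C(=O)C[C@H]2[C@](C)(CCC[C@]2(C)C=O)C=1
A3 | alternative 2 | open-chain triene with Z C1=C10, E-2-methyl enoate, C8 dioxolane and C9 silyloxyethyl arm | C=C/C=C(C)\[C@@H](CCO[Si](C)(C)C(C)(C)C)C1(OCCO1)CC/C=C(\C)C(=O)OC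
A4 | alternative 2 | cis-fused octalin with C1=C2 alkene and C8 dioxolane | C12(OCCO1)CC[C@H]3[C@](C)(C=CC[C@]3(C)C(=O)OC)[C@H]2CCO[Si](C)(C)C(C)(C)C
A5 | alternative 3 | methyl 3-formyl-1-methylcyclohex-2-ene-1-carboxylate (ring-A enal, C4 as in the target) | O=CC1=C[C@@](C)(C(=O)OC)CCC1
A6 | alternative 3 | (E)-5-(tert-butyldimethylsilyloxy)hexa-3,5-dien-1-yl pivalate | C=C(O[Si](C)(C)C(C)(C)C)/C=C/CCOC(=O)C(C)(C)C
A7 | alternative 3 | cis-fused angular aldehyde with C7 silyl enol ether | C1=C(O[Si](C)(C)C(C)(C)C)C[C@H]2[C@](C=O)(CCC[C@]2(C)C(=O)OC)[C@H]1CCOC(=O)C(C)(C)C
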